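**Retrosynthetic overview**
1. Target 23 ← Schenck ene reaction on the C4=C5 alkene of angelate 22 (gives 5α-OOH and C4=C15) ← angeloylation of the 3β-alcohol 19 ← Luche reduction of enone 18.
2. Key disconnection C6–C7 (ring B, closed last): C7 of ring B carries the 1,1-disubstituted acrylate C11(=C13H2)–C12O2Me, and C6 is the γ-carbon of the C3-keto/C4=C5 enone of ring A. Enone 18 is therefore the SN2' product of the extended enolate of bromide 16 attacking C7 while bromide leaves C13.
3. 16 ← allylic bromination with transposition ← Morita–Baylis–Hillman adduct 15 ← aldehyde 13 ← hydroboration–oxidation of the C10 allyl group; the ring-A enone with its C6 and C15 methyls ← Stork–Danheiser transposition.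
4. C10 quaternary stereocentre ← palladium-catalysed decarboxylative asymmetric allylation of enol carbonate 7 ← vinylogous ester of 2-methylcyclohexane-1,3-dione (ring A is present from the start; ring B closes in the key step).

Key step: step 10

Remark: eudesmane numbering is used (ring A = C1–C5 and C10; ring B = C5–C10; C11–C13 = acrylate with C12 the ester carbon; C14 = methyl on C10; C15 = carbon on C4); the target is read as 3β-angeloyloxy, 5α-hydroperoxy, 7α-H, 10β-methyl (3S,5S,7R,10S).
Remark: the sense of induction in step 4 is assumed by analogy with 2-allyl-2-methylcyclohexanone, where the (S)-ligand gives the (S)-ketone; the (R)-ligand is therefore assigned to the (R)-configured 8.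

Step 1
Reactants: 1 2-methylcyclohexane-1,3-dione
Product: 2 3-isobutoxy-2-methylcyclohex-2-en-1-one
Conditions: i-BuOH, p-TsOH·H2O (cat.), toluene, reflux, azeotropic removal of water
Reagents that add atoms: 2-methylpropan-1-ol (isobutanol), CC(C)CO
Why: Acid-catalysed condensation of a cyclic 1,3-dione with a primary alcohol under water removal is the standard vinylogous ester formation and creates no stereocentre.

Step 2
Reactants: 2 3-isobutoxy-2-methylcyclohex-2-en-1-one
Product: 4 rac-3-isobutoxy-2,6-dimethylcyclohex-2-en-1-one, via lithium 5-isobutoxy-6-methylcyclohexa-1,5-dien-1-olate 3 (not isolated)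
Conditions: LDA, THF, −78 °C; MeI, −78 → 0 °C
Reagents that add atoms: iodomethane, CI; lithium diisopropylamide, [Li+].CC(C)[N-]C(C)C (lithium kept only in 3)
Why: Kinetic deprotonation of a 3-alkoxyenone takes place at the α'-carbon C6 and the enolate is methylated there (enolate alkylation), the racemic C6 centre being erased in step 3.

Step 3
Reactants: 4 rac-3-isobutoxy-2,6-dimethylcyclohex-2-en-1-one; 5 allyl chloroformate
Product: 7 allyl 5-isobutoxy-2,6-dimethylcyclohexa-1,5-dien-1-yl carbonate, via lithium 5-isobutoxy-2,6-dimethylcyclohexa-1,5-dien-1-olate 6 (not isolated)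
Conditions: LDA, TMEDA, THF, −78 °C; then 5, −78 °C → rt
Reagents that add atoms: lithium diisopropylamide, [Li+].CC(C)[N-]C(C)C (lithium kept only in 6)
Why: Deprotonation at the now tertiary C6 gives a tetrasubstituted lithium enolate that, with TMEDA present, is acylated on oxygen by the chloroformate (enol carbonate formation).

Step 4
Reactants: 7 allyl 5-isobutoxy-2,6-dimethylcyclohexa-1,5-dien-1-yl carbonate
Product: 8 (R)-6-allyl-3-isobutoxy-2,6-dimethylcyclohex-2-en-1-one
Conditions: Pd2(dba)3 (2.5 mol %), (R)-t-Bu-PHOX (6 mol %), toluene, 30 °C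
Reagents that add atoms: none
Why: Decarboxylative asymmetric allylic alkylation: zerovalent palladium ionises the allyl carbonate, CO2 is lost, and the allylpalladium enolate collapses inside the chiral phosphinooxazoline pocket, which should set the quaternary centre (future C10) as R.

Step 5
Reactants: 8 (R)-6-allyl-3-isobutoxy-2,6-dimethylcyclohex-2-en-1-one
Product: 10 (S)-6-(3-hydroxypropyl)-3-isobutoxy-2,6-dimethylcyclohex-2-en-1-one, via (S)-6-[3-(9-borabicyclo[3.3.1]nonan-9-yl)propyl]-3-isobutoxy-2,6-dimethylcyclohex-2-en-1-one 9 (not isolated)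
Conditions: 9-BBN, THF, 0 °C → rt; then NaOH, H2O2, 0 °C
Reagents that add atoms: 9-borabicyclo[3.3.1]nonane, B1C2CCCC1CCC2 (boron unit kept only in 9); hydrogen peroxide, OO
Why: Anti-Markovnikov hydroboration–oxidation of the terminal alkene is run before the enone is unveiled because the vinylogous ester carbonyl is inert to the borane; the quaternary centre is untouched (its descriptor changes only through the priority rules).

Step 6
Reactants: 10 (S)-6-(3-hydroxypropyl)-3-isobutoxy-2,6-dimethylcyclohex-2-en-1-one
Product: 12 (S)-4-(3-hydroxypropyl)-2,3,4-trimethylcyclohex-2-en-1-one, via (6S)-6-(3-hydroxypropyl)-3-isobutoxy-1,2,6-trimethylcyclohex-2-en-1-ol 11 (not isolated)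
Conditions: MeLi (3 equiv), THF, −78 → 0 °C; then 1 M HCl, rt
Reagents that add atoms: methyllithium, [Li]C; water, O
Why: Stork–Danheiser transposition: 1,2-addition of methyllithium (one equivalent is spent on the hydroxyl group) followed by acid hydrolysis of the enol ether and loss of water moves the carbonyl to C3 and leaves the new methyl (C6) on the β-carbon of the tetrasubstituted enone, without touching the quaternary centre.

Step 7
Reactants: 12 (S)-4-(3-hydroxypropyl)-2,3,4-trimethylcyclohex-2-en-1-one
Product: 13 3-[(1S)-1,2,3-trimethyl-4-oxocyclohex-2-en-1-yl]propanal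
Conditions: Dess–Martin periodinane, NaHCO3, CH2Cl2, 0 °C → rt
Reagents that add atoms: none
Why: Dess–Martin oxidation takes the primary alcohol to the aldehyde (C7) under buffered, non-enolising conditions that leave the enone alone.

Step 8
Reactants: 13 3-[(1S)-1,2,3-trimethyl-4-oxocyclohex-2-en-1-yl]propanal; 14 methyl acrylate
Product: 15 methyl 3-hydroxy-2-methylidene-5-[(1S)-1,2,3-trimethyl-4-oxocyclohex-2-en-1-yl]pentanoate (both carbinol epimers)
Conditions: DABCO (1 equiv), 14 (excess), MeOH, rt, several days
Reagents that add atoms: none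
Why: Morita–Baylis–Hillman reaction: the amine adds to the acrylate and the zwitterionic enolate attacks the unhindered aldehyde; the carbinol centre forms as a mixture, which is harmless because it becomes sp2 in step 9.

Step 9
Reactants: 15 methyl 3-hydroxy-2-methylidene-5-[(1S)-1,2,3-trimethyl-4-oxocyclohex-2-en-1-yl]pentanoate
Product: 16 methyl (Z)-2-(bromomethyl)-5-[(1S)-1,2,3-trimethyl-4-oxocyclohex-2-en-1-yl]pent-2-enoate
Conditions: PBr3, Et2O, 0 °C
Reagents that add atoms: phosphorus tribromide, BrP(Br)Br
Why: Allylic bromination with transposition (SN2' displacement of the activated hydroxyl by bromide) should give the conjugated primary bromide with the chain trans to the ester, i.e. the Z alkene.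

Step 10
Reactants: 16 methyl (Z)-2-(bromomethyl)-5-[(1S)-1,2,3-trimethyl-4-oxocyclohex-2-en-1-yl]pent-2-enoate
Product: 18 methyl 3-oxoeudesma-4,11(13)-dien-12-oate, via potassium (4S)-4-[(3Z)-4-(bromomethyl)-5-methoxy-5-oxopent-3-en-1-yl]-2,4-dimethyl-3-methylidenecyclohex-1-en-1-olate 17 (not isolated)
Conditions: KOt-Bu (1.1 equiv), THF/t-BuOH (10:1), 0.005 M, slow addition of 16, −20 → 0 °C; then AcOH
Reagents that add atoms: potassium tert-butoxide, CC(C)(C)[O-].[K+] (potassium kept only in 17)
Why: Proposed new method: under equilibrating conditions tert-butoxide removes a proton from C6 (the only γ-position with hydrogen, because C10 is quaternary) and the potassium dienolate 17 adds through C6 to C7 of the tethered enoate while bromide leaves C13 (SN2', possibly stepwise as conjugate addition and E1cB loss of bromide), which restores the C4=C5 enone and leaves C11=C13 as the acrylate methylene. The closest known reaction types are the γ-alkylation of extended ketone enolates and the SN2' displacement of 2-(bromomethyl)alk-2-enoates by carbon nucleophiles; their intramolecular combination has not been shown. Ring B closes by a 6-(enolendo)-exo-trig attack through a chair-like transition state. C7 is the only new stereocentre and is controlled by C10: the tether must stand pseudo-axial on C10 to reach C6, which leaves the C10 methyl axial on the forming ring, and the branched C11 unit should take the equatorial position at C7, cis to that methyl (7α-H). The step needs attack through C6 rather than C4 or C2: the alkoxide/alcohol medium keeps the cross-conjugated C2 enolate at a low level, direct SN2 at C13 would demand an eight-membered ring, and C4, although the more nucleophilic terminus, already carries the C15 methyl, so its attack on the β-branched C7 would have to join a quaternary to a tertiary carbon inside a bicyclo[3.3.1]nonane and give up enone conjugation, whereas the unhindered C6 terminus leads to the conjugated, unbridged octalone.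

Step 11
Reactants: 18 methyl 3-oxoeudesma-4,11(13)-dien-12-oate
Product: 19 methyl 3β-hydroxyeudesma-4,11(13)-dien-12-oate
Conditions: NaBH4, CeCl3·7H2O, MeOH, −78 °C
Reagents that add atoms: none
Why: Luche reduction gives 1,2-reduction of the enone without touching the acrylate, and axial hydride delivery from the α-face of the half-chair ring A should place the C3 hydroxyl pseudo-equatorial and β, cis to the C10 methyl.

Step 12
Reactants: 19 methyl 3β-hydroxyeudesma-4,11(13)-dien-12-oate; 20 angelic acid
Product: 22 methyl 3β-angeloyloxyeudesma-4,11(13)-dien-12-oate, via angelic 2,4,6-trichlorobenzoic anhydride 21 (not isolated)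
Conditions: 20, 2,4,6-trichlorobenzoyl chloride, Et3N, toluene, rt; then 19, 80 °C
Reagents that add atoms: 2,4,6-trichlorobenzoyl chloride, O=C(Cl)c1c(Cl)cc(Cl)cc1Cl (atoms kept only in 21)
Why: Yamaguchi-type esterification through the preformed mixed anhydride, without a nucleophilic amine catalyst, should acylate the hindered allylic alcohol with retention at C3 while avoiding isomerisation of the angelate to the tiglate.

Step 13
Reactants: 22 methyl 3β-angeloyloxyeudesma-4,11(13)-dien-12-oate
Product: 23 methyl 3β-angeloyloxy-5α-hydroperoxyeudesma-4(15),11(13)-dien-12-oate (target)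
Conditions: O2, tetraphenylporphyrin (cat.), visible light, CH2Cl2, −20 °C
Reagents that add atoms: dioxygen, O=O
Why: Schenck ene reaction: singlet oxygen should react only with the electron-rich tetrasubstituted C4=C5 alkene, bond to C5 from the α-face opposite the axial C10 methyl and take a hydrogen from the C15 methyl (C6 has no axial hydrogen on that face and the C3 hydrogen is geminal to the acyloxy group), giving the 5α-hydroperoxide and the exocyclic C4=C15 alkene.

**Compound list**
1 | 2-methylcyclohexane-1,3-dione | CC1C(=O)CCCC1=O | starting material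
2 | 3-isobutoxy-2-methylcyclohex-2-en-1-one | CC(C)COC1=C(C)C(=O)CCC1 | intermediate
3 | lithium 5-isobutoxy-6-methylcyclohexa-1,5-dien-1-olate (not isolated) | [Li+].[O-]C1=CCCC(OCC(C)C)=C1C | intermediate
4 | rac-3-isobutoxy-2,6-dimethylcyclohex-2-en-1-one | CC(C)COC1=C(C)C(=O)C(C)CC1 | intermediate
5 | allyl chloroformate | C=CCOC(=O)Cl | starting material
6 | lithium 5-isobutoxy-2,6-dimethylcyclohexa-1,5-dien-1-olate (not isolated) | [Li+].[O-]C1=C(C)CCC(OCC(C)C)=C1C | intermediate
7 | allyl 5-isobutoxy-2,6-dimethylcyclohexa-1,5-dien-1-yl carbonate | C=CCOC(=O)OC1=C(C)CCC(OCC(C)C)=C1C | intermediate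
8 | (R)-6-allyl-3-isobutoxy-2,6-dimethylcyclohex-2-en-1-one | C=CC[C@@]1(C)CCC(OCC(C)C)=C(C)C1=O | intermediate
9 | (S)-6-[3-(9-borabicyclo[3.3.1]nonan-9-yl)propyl]-3-isobutoxy-2,6-dimethylcyclohex-2-en-1-one (not isolated) | B1(C2CCCC1CCC2)CCC[C@@]3(C)CCC(OCC(C)C)=C(C)C3=O | intermediate
10 | (S)-6-(3-hydroxypropyl)-3-isobutoxy-2,6-dimethylcyclohex-2-en-1-one | OCCC[C@@]1(C)CCC(OCC(C)C)=C(C)C1=O | intermediate
11 | (6S)-6-(3-hydroxypropyl)-3-isobutoxy-1,2,6-trimethylcyclohex-2-en-1-ol (C1 epimers, present as its dilithium alkoxide, not isolated) | OCCC[C@@]1(C)CCC(OCC(C)C)=C(C)C1(C)O | intermediate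
12 | (S)-4-(3-hydroxypropyl)-2,3,4-trimethylcyclohex-2-en-1-one | OCCC[C@@]1(C)CCC(=O)C(C)=C1C | intermediate
13 | 3-[(1S)-1,2,3-trimethyl-4-oxocyclohex-2-en-1-yl]propanal | O=CCC[C@@]1(C)CCC(=O)C(C)=C1C | intermediate
14 | methyl acrylate | C=CC(=O)OC | starting material
15 | methyl 3-hydroxy-2-methylidene-5-[(1S)-1,2,3-trimethyl-4-oxocyclohex-2-en-1-yl]pentanoate (both carbinol epimers) | C=C(C(=O)OC)C(O)CC[C@@]1(C)CCC(=O)C(C)=C1C | intermediate
16 | methyl (Z)-2-(bromomethyl)-5-[(1S)-1,2,3-trimethyl-4-oxocyclohex-2-en-1-yl]pent-2-enoate | COC(=O)/C(CBr)=C/CC[C@@]1(C)CCC(=O)C(C)=C1C | intermediate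
17 | potassium (4S)-4-[(3Z)-4-(bromomethyl)-5-methoxy-5-oxopent-3-en-1-yl]-2,4-dimethyl-3-methylidenecyclohex-1-en-1-olate (extended enolate of 16, not isolated) | COC(=O)/C(CBr)=C/CC[C@@]1(C)CCC([O-])=C(C)C1=C.[K+] | intermediate
18 | methyl 3-oxoeudesma-4,11(13)-dien-12-oate; methyl 2-[(2R,4aS)-4a,8-dimethyl-7-oxo-1,2,3,4,4a,5,6,7-octahydronaphthalen-2-yl]prop-2-enoate | C=C(C(=O)OC)[C@@H]1CC[C@@]2(C)CCC(=O)C(C)=C2C1 | intermediate
19 | methyl 3β-hydroxyeudesma-4,11(13)-dien-12-oate (3S,7R,10S) | C=C(C(=O)OC)[C@@H]1CC[C@@]2(C)CC[C@H](O)C(C)=C2C1 | intermediate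
20 | angelic acid, (Z)-2-methylbut-2-enoic acid | C/C=C(/C)C(=O)O | starting material
21 | angelic 2,4,6-trichlorobenzoic anhydride (not isolated) | C/C=C(/C)C(=O)OC(=O)c1c(Cl)cc(Cl)cc1Cl | intermediate
22 | methyl 3β-angeloyloxyeudesma-4,11(13)-dien-12-oate (3S,7R,10S) | C=C(C(=O)OC)[C@@H]1CC[C@@]2(C)CC[C@H](OC(=O)/C(C)=C\C)C(C)=C2C1 | intermediate
23 | methyl 3β-angeloyloxy-5α-hydroperoxyeudesma-4(15),11(13)-dien-12-oate (3S,5S,7R,10S) | C=C(C(=O)OC)[C@@H]1CC[C@@]2(C)CC[C@H](OC(=O)/C(C)=C\C)C(=C)[C@]2(OO)C1 | target

Total step count: 13. Longest linear sequence: 13 steps (1 → 23).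

**Steps most likely to fail**

Step 10 (Proposed new method). The closure may run through C4 or through the C2 enolate to bridged bicyclo[3.3.1]nonanes, the base may strip HBr from the bromomethyl enoate to a diene, or ring B may close through the transition state with the C11 unit axial. The fallback uses known reaction types, sets out from aldehyde 13 and returns at 18. Knoevenagel condensation of 13 with trimethyl phosphonoacetate (TiCl4, N-methylmorpholine, THF, 0 °C) should give methyl 2-(dimethoxyphosphoryl)-5-[(1S)-1,2,3-trimethyl-4-oxocyclohex-2-en-1-yl]pent-2-enoate F1. NaOMe in MeOH (rt to 50 °C) should then effect an intramolecular vinylogous Michael addition of C6 to C7; because this addition is reversible it is expected to settle on the conjugated, unbridged adduct with the side chain equatorial, methyl 2-(dimethoxyphosphoryl)-2-[(2R,4aS)-4a,8-dimethyl-7-oxo-1,2,3,4,4a,5,6,7-octahydronaphthalen-2-yl]acetate F2. Horner–Wadsworth–Emmons methylenation of F2 with aqueous formaldehyde and K2CO3 should then install C13 and deliver 18.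

Step 13. Site and face selectivity of the ene reaction may erode (hydrogen abstraction at C3 or C6, attack from the β-face), or the hydroperoxide may react further. The fallback sets out from 22 and returns at 23 without singlet oxygen. Hydroxyselenation of 22 (PhSeCl, MeCN/H2O, rt) should add selenium from the open α-face to C4 and water to C5, the carbon remote from the acyloxy-bearing C3, giving methyl 3β-angeloyloxy-5β-hydroxy-4α-(phenylselanyl)eudesm-11(13)-en-12-oate F3. Oxidation (H2O2, pyridine, CH2Cl2, 0 °C) should give the selenoxide of F3, methyl 3β-angeloyloxy-5β-hydroxy-4α-(phenylseleninyl)eudesm-11(13)-en-12-oate F4, whose syn-elimination avoids both oxygen-bearing neighbours and should run into the C15 methyl to give methyl 3β-angeloyloxy-5β-hydroxyeudesma-4(15),11(13)-dien-12-oate F5. Acid-catalysed perhydrolysis of F5 (50% H2O2, cat. H2SO4, Et2O, 0 °C) through the allyl cation, with H2O2 expected at the tertiary terminus C5 from the face opposite the C10 methyl, should give 23.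

Step 12. The angelate may isomerise to the tiglate, or acylation of the hindered allylic alcohol may stall. The fallback sets out from 19 and returns at 22 by building the Z alkene on the molecule. Esterification of 19 with 2-[bis(2,2,2-trifluoroethoxy)phosphoryl]propanoic acid (EDC·HCl, DMAP, CH2Cl2) should give methyl 3β-{2-[bis(2,2,2-trifluoroethoxy)phosphoryl]propanoyloxy}eudesma-4,11(13)-dien-12-oate F6. Still–Gennari olefination of F6 with acetaldehyde (KHMDS, 18-crown-6, THF, −78 °C) should give the (Z)-2-methylbut-2-enoate 22.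

**Further compounds**
F1 | step 10 | methyl 2-(dimethoxyphosphoryl)-5-[(1S)-1,2,3-trimethyl-4-oxocyclohex-2-en-1-yl]pent-2-enoate (E/Z mixture) | COC(=O)C(=CCC[C@@]1(C)CCC(=O)C(C)=C1C)P(=O)(OC)OC
F2 | step 10 | methyl 2-(dimethoxyphosphoryl)-2-[(2R,4aS)-4a,8-dimethyl-7-oxo-1,2,3,4,4a,5,6,7-octahydronaphthalen-2-yl]acetate (epimers at the phosphonate carbon) | COC(=O)C([C@@H]1CC[C@@]2(C)CCC(=O)C(C)=C2C1)P(=O)(OC)OC
F3 | step 13 | methyl 3β-angeloyloxy-5β-hydroxy-4α-(phenylselanyl)eudesm-11(13)-en-12-oate | C=C(C(=O)OC)[C@@H]1CC[C@@]2(C)CC[C@H](OC(=O)/C(C)=C\C)[C@@](C)([Se]c3ccccc3)[C@@]2(O)C1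
F4 | step 13 | methyl 3β-angeloyloxy-5β-hydroxy-4α-(phenylseleninyl)eudesm-11(13)-en-12-oate (selenoxide of F3) | C=C(C(=O)OC)[C@@H]1CC[C@@]2(C)CC[C@H](OC(=O)/C(C)=C\C)[C@@](C)([Se](=O)c3ccccc3)[C@@]2(O)C1
F5 | step 13 | methyl 3β-angeloyloxy-5β-hydroxyeudesma-4(15),11(13)-dien-12-oate | C=C(C(=O)OC)[C@@H]1CC[C@@]2(C)CC[C@H](OC(=O)/C(C)=C\C)C(=C)[C@@]2(O)C1
F6 | step 12 | methyl 3β-{2-[bis(2,2,2-trifluoroethoxy)phosphoryl]propanoyloxy}eudesma-4,11(13)-dien-12-oate | C=C(C(=O)OC)[C@@H]1CC[C@@]2(C)CC[C@H](OC(=O)C(C)P(=O)(OCC(F)(F)F)OCC(F)(F)F)C(C)=C2C1
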